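A direct plan would build ring A from open-chain pieces and aromatize it late.
It would make 3-[3-(benzyloxy)phenyl]propanal (A1) in three steps from a phenolic acid, join it by a Horner–Wadsworth–Emmons reaction with an α-benzylated ketophosphonate to the enone A2, add a malonic ester (Michael–Claisen annulation), hydrolyse and decarboxylate to the cyclohexane-1,3-dione A3, aromatize with iodine in methanol to the dimethyl ether A4 and remove the benzyl groups by hydrogenolysis.
Weak point 1: the run-up to A1 (double benzylation, LiAlH4 reduction, TEMPO oxidation) would spend three steps on protecting-group and oxidation-level changes that form no skeletal bond.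
Weak point 2: the annulation would need a malonate anion to add to the hindered β-carbon of the trisubstituted enone A2, which itself comes from a slow olefination with an α-branched phosphonate; it would also set three stereocentres that are all destroyed later.
Weak point 3: the iodine–methanol aromatization of A3 would have to oxidize the ring and etherify both oxygens in one late step, on an unsymmetrical dione whose electron-rich product invites ring iodination and incomplete methylation.

**Retrosynthetic overview**
Numbering: ring A = C1 (CH2CH2 bridge to ring B), C2 (4-hydroxybenzyl, ring C), C3 (OMe), C4 (H), C5 (OMe), C6 (H). The target has no stereocentre, and the (E) geometry of the styryl intermediates is of no consequence.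
The 3,5-dioxygenated ring A with carbon substituents at C1 and C2 is a folded 1,3,5-triketone, whose anhydro form is a 2,6-disubstituted 4-pyrone. The key disconnection is therefore the aldol bond C1–C2 of ring A, leading back to triketone 6 and pyrone 5.
Pyrone 5 comes from commercial 2,6-dimethyl-4-pyrone 1 through its two methyl groups. One is benzylated with 2 and becomes ring carbon C2 (the CH2 of 2 becomes the diarylmethane carbon). The other is condensed with aldehyde 4 and becomes the bridge carbon on C1.
Rings B and C are bought. Ring A is made last, from the pyrone ring, by ring opening and reclosure; O-methylation and one hydrogenation (styryl bond and both benzyl ethers) finish the synthesis.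
The design has no redox or protecting-group run-up (the benzyl ethers arrive with 2 and 4 and leave in the last step), no conjugate addition to a hindered enone, no discarded stereocentre and no oxidative aromatization, because the oxygen pattern is already in the pyrone.

Key step: step 3

**Route**

Step 1
Reactants: 1 2,6-dimethyl-4H-pyran-4-one; 2 1-(benzyloxy)-4-(chloromethyl)benzene
Product: 3 2-{2-[4-(benzyloxy)phenyl]ethyl}-6-methyl-4H-pyran-4-one
Conditions: 1 (1.5 equiv), LiN(SiMe3)2 (1.4 equiv), THF, −78 °C; then 2 (1.0 equiv), NaI (10 mol %), −78 °C → rt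
Reagents that add atoms: none
Why: Kinetic deprotonation of one lateral methyl group gives the cross-conjugated lithium dienolate, which is alkylated at its exocyclic carbon by the reactive benzylic chloride (lateral alkylation of a 2-methyl-4-pyrone, SN2 displacement with iodide catalysis), the excess of 1 suppressing a second alkylation.

Step 2
Reactants: 3 2-{2-[4-(benzyloxy)phenyl]ethyl}-6-methyl-4H-pyran-4-one; 4 3-(benzyloxy)benzaldehyde
Product: 5 2-{2-[4-(benzyloxy)phenyl]ethyl}-6-{(E)-2-[3-(benzyloxy)phenyl]ethenyl}-4H-pyran-4-one
Conditions: 4 (1.05 equiv), NaOEt (1.2 equiv), EtOH, rt → 50 °C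
Reagents that add atoms: none
Why: Base-mediated vinylogous aldol condensation (Claisen–Schmidt type) of the pyrone methyl group with the non-enolizable aldehyde, as known for 2,6-dimethyl-4-pyrone and aryl aldehydes, should take place at the less hindered methyl rather than at the methylene group and end by E1cB loss of water in the conjugated (E)-styryl compound.

Step 3
Reactants: 5 2-{2-[4-(benzyloxy)phenyl]ethyl}-6-{(E)-2-[3-(benzyloxy)phenyl]ethenyl}-4H-pyran-4-one
Product: 7 4-[4-(benzyloxy)benzyl]-5-{(E)-2-[3-(benzyloxy)phenyl]ethenyl}benzene-1,3-diol, via open-chain triketone 6 (not isolated)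
Conditions: KOH (8 equiv), EtOH–H2O (2:1), degassed, argon, 80 °C; then 2 M HCl, 0 °C
Reagents that add atoms: water, O
Why: Hydroxide adds to C2 or C6 of the 4-pyrone (conjugate addition to the vinylogous ester, then ring opening) and gives the enolates of triketone 6, in which the carbon bearing the 4-(benzyloxy)benzyl group is the only terminal carbon with hydrogen α to a carbonyl; its enolate adds to the cinnamoyl carbonyl, water is lost and the two remaining carbonyl groups enolize to the resorcinol. The closest known reaction type is the classical alkali conversion of 2,6-dimethyl-4-pyrone (through heptane-2,4,6-trione) into orcinol, together with the base-induced aldol cyclizations of 3,5,7-triketones and triketo acids, cinnamoyl-terminated ones included, to resorcinols and stilbenes. Ring A closes in a 6-(enolendo)-exo-trig aldol mode that forms the C1–C2 bond of the target, so that five pyrone carbons and one lateral carbon become the six carbons of ring A. No stereocentre is formed, because the aldol carbon becomes aromatic. The step needs regioselectivity between the two chain ends and C- over O-closure: the styryl group has no enolizable hydrogen, so only the wanted aldol direction exists, and reclosure to the pyrone or oxa-Michael addition to the styryl group are reversible in base whereas aromatization is not. Air is excluded because the electron-rich resorcinolate is easily oxidized, and the benzyl ethers are inert to hydroxide.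

Step 4
Reactants: 7 4-[4-(benzyloxy)benzyl]-5-{(E)-2-[3-(benzyloxy)phenyl]ethenyl}benzene-1,3-diol
Product: 8 2-[4-(benzyloxy)benzyl]-1-{(E)-2-[3-(benzyloxy)phenyl]ethenyl}-3,5-dimethoxybenzene
Conditions: MeI (4 equiv), K2CO3 (4 equiv), DMF, rt
Reagents that add atoms: iodomethane, CI
Why: Williamson etherification of both phenoxides with iodomethane under carbonate gives O-methylation only, and the benzyl ethers and the stilbene are inert.

Step 5
Reactants: 8 2-[4-(benzyloxy)benzyl]-1-{(E)-2-[3-(benzyloxy)phenyl]ethenyl}-3,5-dimethoxybenzene
Product: 9 3-{2-[2-(4-hydroxybenzyl)-3,5-dimethoxyphenyl]ethyl}phenol (Gymconopin D)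
Conditions: H2 (1 atm), 10% Pd/C, EtOAc–MeOH, rt
Reagents that add atoms: none
Why: Heterogeneous catalytic hydrogenation saturates the stilbene double bond and cleaves both aryl benzyl ethers by hydrogenolysis in the same operation, whereas the aryl methyl ethers and the diarylmethane C–C bonds are stable under these mild conditions.

**Compound list**

1 | 2,6-dimethyl-4H-pyran-4-one | Cc1cc(=O)cc(C)o1 | starting material
2 | 1-(benzyloxy)-4-(chloromethyl)benzene | ClCc1ccc(OCc2ccccc2)cc1 | starting material
3 | 2-{2-[4-(benzyloxy)phenyl]ethyl}-6-methyl-4H-pyran-4-one | Cc1cc(=O)cc(CCc2ccc(OCc3ccccc3)cc2)o1 | intermediate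
4 | 3-(benzyloxy)benzaldehyde | O=Cc1cccc(OCc2ccccc2)c1 | starting material
5 | 2-{2-[4-(benzyloxy)phenyl]ethyl}-6-{(E)-2-[3-(benzyloxy)phenyl]ethenyl}-4H-pyran-4-one | O=c1cc(CCc2ccc(OCc3ccccc3)cc2)oc(/C=C/c2cccc(OCc3ccccc3)c2)c1 | intermediate
6 | (E)-9-[3-(benzyloxy)phenyl]-1-[4-(benzyloxy)phenyl]non-8-ene-3,5,7-trione (present as enolates) | O=C(CCc1ccc(OCc2ccccc2)cc1)CC(=O)CC(=O)/C=C/c1cccc(OCc2ccccc2)c1 | intermediate (not isolated)
7 | 4-[4-(benzyloxy)benzyl]-5-{(E)-2-[3-(benzyloxy)phenyl]ethenyl}benzene-1,3-diol | Oc1cc(O)c(Cc2ccc(OCc3ccccc3)cc2)c(/C=C/c2cccc(OCc3ccccc3)c2)c1 | intermediate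
8 | 2-[4-(benzyloxy)benzyl]-1-{(E)-2-[3-(benzyloxy)phenyl]ethenyl}-3,5-dimethoxybenzene | COc1cc(OC)c(Cc2ccc(OCc3ccccc3)cc2)c(/C=C/c2cccc(OCc3ccccc3)c2)c1 | intermediate
9 | 3-{2-[2-(4-hydroxybenzyl)-3,5-dimethoxyphenyl]ethyl}phenol | COc1cc(CCc2cccc(O)c2)c(Cc2ccc(O)cc2)c(OC)c1 | target

**Step count and risks**

Total step count: 5. Longest linear sequence: 5 steps (1 → 3 → 5 → 7 → 8 → 9).

Steps most likely to fail:

1. Step 3 (key step). Hydroxide may cleave the triketone (retro-Claisen cleavage, or retro-aldol loss of the aldehyde from the cinnamoyl end) faster than the slow aldol closure from a substituted methylene carbon. The fallback takes ring A from a bought arene; it sets out from 4 and comes back at 8. Horner–Wadsworth–Emmons olefination of 4 (NaH, THF, 0 °C → rt) with diethyl (2-bromo-3,5-dimethoxybenzyl)phosphonate F1 would give 2-bromo-1-{(E)-2-[3-(benzyloxy)phenyl]ethenyl}-3,5-dimethoxybenzene F2. F1 is obtained from commercial diethyl (3,5-dimethoxybenzyl)phosphonate and N-bromosuccinimide in MeCN (bromination para to a methoxy group). Bromine–lithium exchange on F2 (n-BuLi, THF, −78 °C), transmetalation with ZnCl2 and Negishi coupling with 2 [Pd(PPh3)4, THF, 50 °C] would then give 8.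

2. Step 2. Condensation may also occur at the methylene group next to the pyrone or a second time on the product, and ethoxide may open the pyrone ring. The fallback attaches the two side chains in the reverse order; it sets out from 1 and comes back at 5. Condensation of 1 (3 equiv) with 4 (NaOEt, EtOH) would give 2-{(E)-2-[3-(benzyloxy)phenyl]ethenyl}-6-methyl-4H-pyran-4-one F3, in which the methyl group is the only lateral C–H acid left. Deprotonation with LiN(SiMe3)2 (THF, −78 °C) and alkylation with 2 would then give 5 directly.

3. Step 1. Proton transfer between product and dienolate may lead to polyalkylation, and metalation of a ring position may compete. The fallback builds pyrone 3 from an open chain; it sets out from 2 and comes back at 3. Alkylation of the dianion of pentane-2,4-dione [LiN(i-Pr)2, 2.1 equiv, THF, 0 °C] with 2 at the terminal carbon would give 6-[4-(benzyloxy)phenyl]hexane-2,4-dione F4. Its dianion [LiN(i-Pr)2, 3 equiv] would be acetylated at the methyl terminus with ethyl acetate to 8-[4-(benzyloxy)phenyl]octane-2,4,6-trione F5. Acid cyclodehydration (p-TsOH, toluene, reflux, water separator) would close the pyrone ring and give 3.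

**Further compounds**

F1 | step 3 | diethyl (2-bromo-3,5-dimethoxybenzyl)phosphonate | CCOP(=O)(OCC)Cc1cc(OC)cc(OC)c1Br
F2 | step 3 | 2-bromo-1-{(E)-2-[3-(benzyloxy)phenyl]ethenyl}-3,5-dimethoxybenzene | COc1cc(OC)c(Br)c(/C=C/c2cccc(OCc3ccccc3)c2)c1
F3 | step 2 | 2-{(E)-2-[3-(benzyloxy)phenyl]ethenyl}-6-methyl-4H-pyran-4-one | Cc1cc(=O)cc(/C=C/c2cccc(OCc3ccccc3)c2)o1
F4 | step 1 | 6-[4-(benzyloxy)phenyl]hexane-2,4-dione | CC(=O)CC(=O)CCc1ccc(OCc2ccccc2)cc1
F5 | step 1 | 8-[4-(benzyloxy)phenyl]octane-2,4,6-trione | CC(=O)CC(=O)CC(=O)CCc1ccc(OCc2ccccc2)cc1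
A1 | direct plan | 3-[3-(benzyloxy)phenyl]propanal | O=CCCc1cccc(OCc2ccccc2)c1
A2 | direct plan | (E)-3-[4-(benzyloxy)benzyl]-6-[3-(benzyloxy)phenyl]hex-3-en-2-one | CC(=O)/C(Cc1ccc(OCc2ccccc2)cc1)=C/CCc1cccc(OCc2ccccc2)c1
A3 | direct plan | trans-4-[4-(benzyloxy)benzyl]-5-{2-[3-(benzyloxy)phenyl]ethyl}cyclohexane-1,3-dione (racemic) | O=C1CC(=O)[C@H](Cc2ccc(OCc3ccccc3)cc2)[C@@H](CCc2cccc(OCc3ccccc3)c2)C1
A4 | direct plan | 2-[4-(benzyloxy)benzyl]-1-{2-[3-(benzyloxy)phenyl]ethyl}-3,5-dimethoxybenzene | COc1cc(CCc2cccc(OCc3ccccc3)c2)c(Cc2ccc(OCc3ccccc3)cc2)c(OC)c1
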